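Compare, flask by flask, how fast step 3 clears the intermediate with how fast step 2 makes it.

    substrate + target → side product (k1 = 9.4 × 10⁻⁴ /M/s)
    substrate → intermediate (k2 = 7.7 × 10⁻⁴ /s)
    partner + intermediate → target (k3 = 6.1 × 10⁻⁴ /M/s)

all flasks: substrate 0.55 M; time 8.0 h
- autumn: partner 0.300 M
- dawn: partner 0.600 M
- spring: partner 1.20 M
- dusk: partner 2.00 M

- in percentages every species weighs as the substrate in it: one side product counts as two
- "hardly changes" means that all values lie within two and a half points (for a concentration: within two and a half percent of the largest)
- run time (autumn): 8.0 h
- a step back or a flat step of under half a point counts as no turn

- amount of target at the end, in percent of the substrate charged for autumn, dawn, spring, dusk, in this order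
- the course of these numbers from the first flask to the last (rises, then falls / rises all the way / falls, then rises / falls all the way / hardly changes)

How much target can the partner carry? One partner gives one target. In autumn c(partner) is below c(substrate), which makes the partner the limiting reagent and holds target to at most 54.5% of the charge. The dawn charge allows 109%, so that ceiling no longer binds there.

Does target meet substrate? In autumn the substrate has a half-life of 0.25 h by step 2, and target at the charged c(substrate) has a half-life of 0.37 h by step 1, short against the run. Target formed while substrate stands is therefore at risk, and the question becomes when target forms.

With the partner near its charge, step 3 is pseudo-first-order in intermediate, so a single concentration can be reckoned: the matching concentration 1.26 M, the c(partner) at which intermediate is used at the same relative pace as substrate. Autumn lies 0.623 of a power of ten below it, so substrate goes first and target comes later. Dusk lies 0.201 of a power of ten above it, so target grows beside substrate and side product should gain. My reckoning scores the possible courses by these ratios and by the autumn ceiling, and commits to a row that rises, then falls.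

The forecast gives 48%, 81%, 77% and 71%, a course that rises, then falls, because “more partner makes target sooner, while substrate is still present to destroy it”. It agrees with my course and adds numbers that my reckoning does not give. Its shape goes wrong if the highest value moves to the first flask, at 0.300 M, or to the last, at 2.00 M.

The flasks give 50.0%, 82.7%, 80.3% and 75.6%, a course that rises, then falls, with the turn read at 0.71 M of partner. A dusk flask without step 1 ends at 100% target. Autumn, at 0.238 of the matching concentration, ends with 8.12% side product, and dusk, at 1.59 of it, ends with 24.4%.

The rate constants were chosen freely; the rest is arithmetic.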